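The route rests on cutting the C1–C2 bond of ring B. C1 bears a 4-hydroxy-3-methoxyphenyl ring, so ionization there gives a para-quinone methide with C1 as its electrophilic end. C2=C3, with the benzylic C4 methylene on C4a of ring A, is the matching nucleophile. In one operation a chiral phosphoric acid dehydrates a racemic diaryl carbinol, closes ring B, sets C1 and C2 (trans) and leaves the C3=C4 alkene. In precursor 18 only the pendant phenol is free. It comes from 6-bromovanillin (formyl carbon becomes C4, bromine marks C8a, hence OMe on C6 and O on C7), a (Z)-iodobutenediol unit and a guaiacyl Grignard reagent.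

Key step: step 11

Remark on locants: C1–C8a are those of the 1,2-dihydronaphthalene of the target. Ring A is the benzo ring and ring B is C1–C2–C3–C4–C4a–C8a.

Remark on ring A: a bromo-isovanillin has the right oxygen pattern only if its formyl carbon is C1, and C4 then has no carbon source. 6-Bromovanillin supplies C4 from its formyl group and already has the 6-OMe/7-O pattern.

Remark on the catalyst: the sense of induction in step 11 cannot be derived by analogy. The enantiomer of 3,3'-bis(2,4,6-triisopropylphenyl)-1,1'-binaphthyl-2,2'-diyl hydrogen phosphate used is the one that turns out to favour the (1S,2R) series.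

Step 1
Reactants: 1 but-2-yne-1,4-diol
Product: 2 4-(tert-butyldimethylsilyloxy)but-2-yn-1-ol
Conditions: 1 (3 equiv), TBSCl (1 equiv), imidazole, THF/DMF, 0 °C
Reagents that add atoms: tert-butyldimethylsilyl chloride CC(C)(C)[Si](C)(C)Cl
Why: Imidazole-promoted O-silylation with the symmetrical diol in excess should favour the mono-ether, and the surplus diol is washed out with water.

Step 2
Reactants: 2 4-(tert-butyldimethylsilyloxy)but-2-yn-1-ol
Product: 4 (Z)-4-(tert-butyldimethylsilyloxy)-3-iodobut-2-en-1-ol, via cyclic vinylalanate 3 (not isolated)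
Conditions: NaAlH2(OCH2CH2OMe)2 (1.5 equiv), THF, 0 °C; I2, THF, −78 → 0 °C
Reagents that add atoms: iodine II
Why: In this hydroxyl-directed trans-hydroalumination the bound aluminium hydride delivers H to the near alkyne carbon and Al to the far one within five-membered alanate 3, and iodinolysis with retention leaves iodine cis to CH2OH, while 0 °C holds back β-elimination of the silyloxy group.

Step 3
Reactants: 5 2-bromo-4-hydroxy-5-methoxybenzaldehyde (6-bromovanillin)
Product: 6 2-bromo-4-(tert-butyldimethylsilyloxy)-5-methoxybenzaldehyde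
Conditions: TBSCl, imidazole, CH2Cl2, 23 °C
Reagents that add atoms: tert-butyldimethylsilyl chloride CC(C)(C)[Si](C)(C)Cl
Why: This is a standard phenol silylation, and the aryl TBS ether tolerates hydride, zinc, butyllithium, Grignard reagent and weak acid yet falls to fluoride at the end.

Step 4
Reactants: 6 2-bromo-4-(tert-butyldimethylsilyloxy)-5-methoxybenzaldehyde
Product: 7 [2-bromo-4-(tert-butyldimethylsilyloxy)-5-methoxyphenyl]methanol
Conditions: NaBH4, THF/MeOH, 0 °C
Reagents that add atoms: none
Why: Borohydride reduces the aryl aldehyde, and the aryl bromide and aryl silyl ether are inert at 0 °C.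

Step 5
Reactants: 7 [2-bromo-4-(tert-butyldimethylsilyloxy)-5-methoxyphenyl]methanol
Product: 8 2-bromo-4-(tert-butyldimethylsilyloxy)-5-methoxybenzyl chloride
Conditions: SOCl2, pyridine, CH2Cl2, 0 °C
Reagents that add atoms: thionyl chloride O=S(Cl)Cl
Why: Chlorodehydroxylation of an electron-rich benzylic alcohol is fast, and pyridine takes up HCl so that the silyl ether never meets free acid.

Step 6
Reactants: 8 2-bromo-4-(tert-butyldimethylsilyloxy)-5-methoxybenzyl chloride; 4 (Z)-4-(tert-butyldimethylsilyloxy)-3-iodobut-2-en-1-ol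
Product: 10 (E)-4-[2-bromo-4-(tert-butyldimethylsilyloxy)-5-methoxyphenyl]-3-[(tert-butyldimethylsilyloxy)methyl]but-2-en-1-ol, via benzylzinc chloride 9 (not isolated)
Conditions: 8, Zn dust, LiCl, THF, 23 °C; slow addition (1.4 equiv) to 4, Pd(PPh3)4 (5 mol %), THF, 23 °C
Reagents that add atoms: none
Why: LiCl-assisted zinc insertion takes the benzylic C–Cl and not the aryl C–Br bond, and the Negishi coupling proceeds with retention at the alkenyl iodide, which adds to zerovalent palladium far faster than the hindered electron-rich aryl bromide; a slight excess added slowly allows for the free hydroxyl, and coupling before acetylation avoids π-allyl formation from an allylic acetate.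

Step 7
Reactants: 10 (E)-4-[2-bromo-4-(tert-butyldimethylsilyloxy)-5-methoxyphenyl]-3-[(tert-butyldimethylsilyloxy)methyl]but-2-en-1-ol
Product: 12 5-(tert-butyldimethylsilyloxy)-2-{(E)-2-[(tert-butyldimethylsilyloxy)methyl]-4-hydroxybut-2-enyl}-4-methoxybenzaldehyde, via dilithio species 11 (not isolated)
Conditions: n-BuLi (2.2 equiv), THF, −78 °C; DMF, −78 → 0 °C; aq NH4Cl
Reagents that add atoms: N,N-dimethylformamide CN(C)C=O
Why: O-deprotonation, bromine–lithium exchange and formylation with DMF (Bouveault aldehyde synthesis) install C1; at −78 °C exchange outruns deprotonation of the C4 methylene, and silyl migration is excluded because the alkoxide and CH2OTBS are trans on the alkene.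

Step 8
Reactants: 12 5-(tert-butyldimethylsilyloxy)-2-{(E)-2-[(tert-butyldimethylsilyloxy)methyl]-4-hydroxybut-2-enyl}-4-methoxybenzaldehyde
Product: 13 (E)-4-[4-(tert-butyldimethylsilyloxy)-2-formyl-5-methoxyphenyl]-3-[(tert-butyldimethylsilyloxy)methyl]but-2-enyl acetate
Conditions: Ac2O, pyridine, 4-(dimethylamino)pyridine (5 mol %), CH2Cl2, 0 °C
Reagents that add atoms: acetic anhydride CC(=O)OC(C)=O
Why: Nucleophile-catalysed acetylation acts on the only free hydroxyl and leaves the aldehyde and silyl ethers untouched.

Step 9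
Reactants: 14 4-bromo-2-methoxyphenol
Product: 15 (4-bromo-2-methoxyphenoxy)trimethylsilane
Conditions: HN(SiMe3)2 (0.6 equiv), neat, 110 °C; distillation
Reagents that add atoms: hexamethyldisilazane C[Si](C)(C)N[Si](C)(C)C
Why: Silylation with the disilazane gives a distillable aryl TMS ether that survives Grignard formation yet hydrolyses under conditions that spare TBS ethers and the acetate.

Step 10
Reactants: 15 (4-bromo-2-methoxyphenoxy)trimethylsilane; 13 (E)-4-[4-(tert-butyldimethylsilyloxy)-2-formyl-5-methoxyphenyl]-3-[(tert-butyldimethylsilyloxy)methyl]but-2-enyl acetate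
Product: 18 racemic (E)-4-{4-(tert-butyldimethylsilyloxy)-2-[hydroxy(4-hydroxy-3-methoxyphenyl)methyl]-5-methoxyphenyl}-3-[(tert-butyldimethylsilyloxy)methyl]but-2-enyl acetate, via arylmagnesium bromide 16 (not isolated), via aryl TMS ether adduct 17 (not isolated)
Conditions: 15, Mg turnings, THF, 45 °C; 1.1 equiv added to 13, THF, −78 → −30 °C; aq NH4Cl, then MeOH, 23 °C
Reagents that add atoms: none
Why: Grignard addition to the aldehyde is far faster at low temperature than attack on a primary acetate, the very labile aryl TMS ether is lost in the near-neutral work-up while both TBS ethers stay, and the carbinol centre may form racemic because step 11 erases it.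

Step 11
Reactants: 18 racemic (E)-4-{4-(tert-butyldimethylsilyloxy)-2-[hydroxy(4-hydroxy-3-methoxyphenyl)methyl]-5-methoxyphenyl}-3-[(tert-butyldimethylsilyloxy)methyl]but-2-enyl acetate
Product: 20 [(1S,2R)-7-(tert-butyldimethylsilyloxy)-3-[(tert-butyldimethylsilyloxy)methyl]-1-(4-hydroxy-3-methoxyphenyl)-6-methoxy-1,2-dihydronaphthalen-2-yl]methyl acetate, via para-quinone methide 19 (not isolated)
Conditions: 3,3'-bis(2,4,6-triisopropylphenyl)-1,1'-binaphthyl-2,2'-diyl hydrogen phosphate (10 mol %, enantiomer selected for the drawn configuration), 5 Å molecular sieves, CH2Cl2 (0.01 M), −20 → 23 °C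
Reagents that add atoms: none
Why: Proposed new method: the acid dehydrates racemic 18 to planar para-quinone methide 19, so both carbinol antipodes converge, and hydrogen bonding to the quinoid oxygen gives C1 benzhydryl-cation character; C2 then bonds to C1, charge develops on tertiary C3 (where the acetate carbonyl can lend transient support), and the phosphate or the water set free removes an aligned benzylic C4 proton, a stepwise ene-type sequence that ends in the ring-A-conjugated C3=C4 alkene. The closest known reaction types are chiral phosphoric acid catalysed 1,6-additions of π-nucleophiles to para-quinone methides generated in situ from 4-hydroxybenzyl alcohols, chiral Brønsted acid catalysed intramolecular cycloadditions of ortho-quinone methides with unactivated trisubstituted alkenes, and Lewis acid cation–olefin cyclizations; the enantioselective capture of a para-quinone methide by a tethered unactivated alkene is the untested part. Ring B closes 6-endo-trig at the C2=C3 alkene (exo with respect to the methide C=C bond), and the 5-exo mode through C3 is disfavoured because it would build a quaternary carbon and leave a secondary cation. At C2 the (E)-geometry keeps CH2OAc cis to C4, so the half-chair transition state forces it pseudoaxial, while at C1 the quinoid ring also turns pseudoaxial to avoid the peri C8–H and lies anti to CH2OAc, which makes the pair trans; the absolute sense comes from the 2,4,6-triisopropylphenyl walls of the phosphate, which leave one face of C1 open. The step needs chemoselective ionization at C1 only, which the substrate secures through a single free phenol para to C1, the C6 methoxy group para to C8a, a silylated C7 oxygen that is meta to C8a, and primary allylic acetate and silyl ether groups that this weak acid does not ionize, while 0.01 M dilution holds back intermolecular Friedel–Crafts capture. Regioselective termination follows from the C4 hydrogens being the only benzylic ones next to C3.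

Step 12
Reactants: 20 [(1S,2R)-7-(tert-butyldimethylsilyloxy)-3-[(tert-butyldimethylsilyloxy)methyl]-1-(4-hydroxy-3-methoxyphenyl)-6-methoxy-1,2-dihydronaphthalen-2-yl]methyl acetate
Product: 21 [(1S,2R)-7-(tert-butyldimethylsilyloxy)-1-[4-(tert-butyldimethylsilyloxy)-3-methoxyphenyl]-3-[(tert-butyldimethylsilyloxy)methyl]-6-methoxy-1,2-dihydronaphthalen-2-yl]methyl acetate
Conditions: TBSCl, imidazole, DMF, 23 °C
Reagents that add atoms: tert-butyldimethylsilyl chloride CC(C)(C)[Si](C)(C)Cl
Why: Silylation of the only free hydroxyl masks the 4-hydroxyphenyl/C1–H array, which the oxidant of step 14 could otherwise turn into a quinone methide and on to the naphthalene.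

Step 13
Reactants: 21 [(1S,2R)-7-(tert-butyldimethylsilyloxy)-1-[4-(tert-butyldimethylsilyloxy)-3-methoxyphenyl]-3-[(tert-butyldimethylsilyloxy)methyl]-6-methoxy-1,2-dihydronaphthalen-2-yl]methyl acetate
Product: 22 [(1S,2R)-7-(tert-butyldimethylsilyloxy)-1-[4-(tert-butyldimethylsilyloxy)-3-methoxyphenyl]-3-(hydroxymethyl)-6-methoxy-1,2-dihydronaphthalen-2-yl]methyl acetate
Conditions: HF·pyridine, pyridine, THF, 0 °C
Reagents that add atoms: none
Why: Under acidic fluoride a primary alkyl TBS ether cleaves well before aryl TBS ethers (the reverse of the order under basic fluoride), and the buffered, methanol-free medium spares the acetate and avoids solvolysis of the electron-rich cinnamyl-type alcohol.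

Step 14
Reactants: 22 [(1S,2R)-7-(tert-butyldimethylsilyloxy)-1-[4-(tert-butyldimethylsilyloxy)-3-methoxyphenyl]-3-(hydroxymethyl)-6-methoxy-1,2-dihydronaphthalen-2-yl]methyl acetate
Product: 23 [(1S,2R)-7-(tert-butyldimethylsilyloxy)-1-[4-(tert-butyldimethylsilyloxy)-3-methoxyphenyl]-3-formyl-6-methoxy-1,2-dihydronaphthalen-2-yl]methyl acetate
Conditions: activated MnO2 (excess), CH2Cl2, 23 °C
Reagents that add atoms: none
Why: MnO2 oxidises the allylic alcohol under neutral heterogeneous conditions, and C2 is not at risk because its hydrogen is only cross-conjugated with the new aldehyde.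

Step 15
Reactants: 23 [(1S,2R)-7-(tert-butyldimethylsilyloxy)-1-[4-(tert-butyldimethylsilyloxy)-3-methoxyphenyl]-3-formyl-6-methoxy-1,2-dihydronaphthalen-2-yl]methyl acetate
Product: 24 [(1S,2R)-3-formyl-7-hydroxy-1-(4-hydroxy-3-methoxyphenyl)-6-methoxy-1,2-dihydronaphthalen-2-yl]methyl acetate
Conditions: Bu4NF, AcOH (2.5 equiv each), THF, 0 °C
Reagents that add atoms: none
Why: Fluoride cleaves both aryl TBS ethers quickly, and acetic acid protonates the phenoxides so that the acetate, the enal and the C1/C2 centres are never exposed to base.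

Compound list
1 | but-2-yne-1,4-diol | OCC#CCO | starting material
2 | 4-(tert-butyldimethylsilyloxy)but-2-yn-1-ol | OCC#CCO[Si](C)(C)C(C)(C)C | intermediate
3 | sodium cyclic vinylalanate (five-membered O–Al–C=CH–CH2 ring, two 2-methoxyethoxy groups on Al, CH2OTBS on the Al-bearing carbon) | [Na+].COCCO[Al-]1(OCCOC)OCC=C1CO[Si](C)(C)C(C)(C)C | intermediate
4 | (Z)-4-(tert-butyldimethylsilyloxy)-3-iodobut-2-en-1-ol (I cis to CH2OH) | OC/C=C(\I)CO[Si](C)(C)C(C)(C)C | intermediate
5 | 2-bromo-4-hydroxy-5-methoxybenzaldehyde (6-bromovanillin) | O=Cc1cc(OC)c(O)cc1Br | starting material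
6 | 2-bromo-4-(tert-butyldimethylsilyloxy)-5-methoxybenzaldehyde | O=Cc1cc(OC)c(O[Si](C)(C)C(C)(C)C)cc1Br | intermediate
7 | [2-bromo-4-(tert-butyldimethylsilyloxy)-5-methoxyphenyl]methanol | OCc1cc(OC)c(O[Si](C)(C)C(C)(C)C)cc1Br | intermediate
8 | 2-bromo-4-(tert-butyldimethylsilyloxy)-5-methoxybenzyl chloride | ClCc1cc(OC)c(O[Si](C)(C)C(C)(C)C)cc1Br | intermediate
9 | 2-bromo-4-(tert-butyldimethylsilyloxy)-5-methoxybenzylzinc chloride | Cl[Zn]Cc1cc(OC)c(O[Si](C)(C)C(C)(C)C)cc1Br | intermediate
10 | (E)-4-[2-bromo-4-(tert-butyldimethylsilyloxy)-5-methoxyphenyl]-3-[(tert-butyldimethylsilyloxy)methyl]but-2-en-1-ol (ArCH2 cis to CH2OH) | OC/C=C(\Cc1cc(OC)c(O[Si](C)(C)C(C)(C)C)cc1Br)CO[Si](C)(C)C(C)(C)C | intermediate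
11 | dilithio species (lithium alkoxide and aryllithium of 10) | [Li]OC/C=C(\Cc1cc(OC)c(O[Si](C)(C)C(C)(C)C)cc1[Li])CO[Si](C)(C)C(C)(C)C | intermediate
12 | 5-(tert-butyldimethylsilyloxy)-2-{(E)-2-[(tert-butyldimethylsilyloxy)methyl]-4-hydroxybut-2-enyl}-4-methoxybenzaldehyde | O=Cc1cc(O[Si](C)(C)C(C)(C)C)c(OC)cc1C/C(CO[Si](C)(C)C(C)(C)C)=C\CO | intermediate
13 | (E)-4-[4-(tert-butyldimethylsilyloxy)-2-formyl-5-methoxyphenyl]-3-[(tert-butyldimethylsilyloxy)methyl]but-2-enyl acetate | O=Cc1cc(O[Si](C)(C)C(C)(C)C)c(OC)cc1C/C(CO[Si](C)(C)C(C)(C)C)=C\COC(C)=O | intermediate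
14 | 4-bromo-2-methoxyphenol | COc1cc(Br)ccc1O | starting material
15 | (4-bromo-2-methoxyphenoxy)trimethylsilane | COc1cc(Br)ccc1O[Si](C)(C)C | intermediate
16 | [3-methoxy-4-(trimethylsilyloxy)phenyl]magnesium bromide | COc1cc([Mg]Br)ccc1O[Si](C)(C)C | intermediate
17 | racemic aryl TMS ether of 18 | COc1cc(C(O)c2cc(O[Si](C)(C)C(C)(C)C)c(OC)cc2C/C(CO[Si](C)(C)C(C)(C)C)=C\COC(C)=O)ccc1O[Si](C)(C)C | intermediate
18 | racemic (E)-4-{4-(tert-butyldimethylsilyloxy)-2-[hydroxy(4-hydroxy-3-methoxyphenyl)methyl]-5-methoxyphenyl}-3-[(tert-butyldimethylsilyloxy)methyl]but-2-enyl acetate | COc1cc(C(O)c2cc(O[Si](C)(C)C(C)(C)C)c(OC)cc2C/C(CO[Si](C)(C)C(C)(C)C)=C\COC(C)=O)ccc1O | intermediate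
19 | para-quinone methide of 18: 4-(arylmethylidene)-2-methoxycyclohexa-2,5-dien-1-one, either methide geometry, side-chain alkene (E) | COC1=CC(=Cc2cc(O[Si](C)(C)C(C)(C)C)c(OC)cc2C/C(CO[Si](C)(C)C(C)(C)C)=C\COC(C)=O)C=CC1=O | intermediate
20 | [(1S,2R)-7-(tert-butyldimethylsilyloxy)-3-[(tert-butyldimethylsilyloxy)methyl]-1-(4-hydroxy-3-methoxyphenyl)-6-methoxy-1,2-dihydronaphthalen-2-yl]methyl acetate (trans) | COc1cc([C@H]2c3cc(O[Si](C)(C)C(C)(C)C)c(OC)cc3C=C(CO[Si](C)(C)C(C)(C)C)[C@@H]2COC(C)=O)ccc1O | intermediate
21 | pendant-phenol TBS ether of 20, (1S,2R) | COc1cc([C@H]2c3cc(O[Si](C)(C)C(C)(C)C)c(OC)cc3C=C(CO[Si](C)(C)C(C)(C)C)[C@@H]2COC(C)=O)ccc1O[Si](C)(C)C(C)(C)C | intermediate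
22 | (1S,2R)-3-hydroxymethyl bis(aryl TBS ether) acetate | COc1cc([C@H]2c3cc(O[Si](C)(C)C(C)(C)C)c(OC)cc3C=C(CO)[C@@H]2COC(C)=O)ccc1O[Si](C)(C)C(C)(C)C | intermediate
23 | (1S,2R)-3-formyl bis(aryl TBS ether) acetate | COc1cc([C@H]2c3cc(O[Si](C)(C)C(C)(C)C)c(OC)cc3C=C(C=O)[C@@H]2COC(C)=O)ccc1O[Si](C)(C)C(C)(C)C | intermediate
24 | [(1S,2R)-3-formyl-7-hydroxy-1-(4-hydroxy-3-methoxyphenyl)-6-methoxy-1,2-dihydronaphthalen-2-yl]methyl acetate | COc1cc([C@H]2c3cc(O)c(OC)cc3C=C(C=O)[C@@H]2COC(C)=O)ccc1O | target

Total step count: 15. Longest linear sequence: 12 (steps 3–8 and 10–15, from 5).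

Steps most likely to fail

Step 11. The weak acid may activate the methide too little for an alkene that two allylic oxygens deactivate. A 1,2-hydride shift from the CH2OSi group to C3 may compete with proton loss. Facial selectivity may be poor because the counter-anion sits far from C1. The fallback uses known chemistry and sets out from 18. Stoichiometric BF3·OEt2 in CH2Cl2 at −78 °C ionizes the carbinol and runs a classical cation–olefin cyclization under substrate control alone, which should give the trans-dihydronaphthalene as a racemate, that is 20 together with the (1R,2S)-antipode of 20 F1. Preparative chromatography on an amylose tris(3,5-dimethylphenylcarbamate) stationary phase separates the two, and the route is rejoined at 20.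

Step 10. The Grignard reagent may attack the acetate, early loss of the TMS group may quench it, or the very labile carbinol may ionize during work-up. The fallback sets out from 12, before any ester is present. Reagent 16 (2.2 equiv, one of which is spent on the hydroxyl) adds to the aldehyde to give the aryl TMS ether diol F2. The same near-neutral work-up hydrolyses this to the phenolic diol F3. Immobilised Candida antarctica lipase B with vinyl acetate in tert-butyl methyl ether then acetylates only the primary allylic hydroxyl, since phenols and hindered diaryl carbinols are not accepted. The route is rejoined at 18.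

Step 6. The free hydroxyl may protonate the benzylzinc reagent, Wurtz-type homocoupling may occur, zerovalent palladium may insert into the aryl C–Br bond, or the alkene geometry may erode. The fallback reverses the polarity and sets out from 4. Stannylation with Bu3SnSnBu3 and Pd(PPh3)4 in toluene at 80 °C gives (Z)-4-(tert-butyldimethylsilyloxy)-3-(tributylstannyl)but-2-en-1-ol F4, which is indifferent to its own hydroxyl. Stille coupling of F4 with benzylic chloride 8 (Pd2(dba)3, AsPh3, CuI, DMF, 40 °C) proceeds with retention under neutral conditions and rejoins the route at 10.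

Further compounds
F1 | step 11 | [(1R,2S)-7-(tert-butyldimethylsilyloxy)-3-[(tert-butyldimethylsilyloxy)methyl]-1-(4-hydroxy-3-methoxyphenyl)-6-methoxy-1,2-dihydronaphthalen-2-yl]methyl acetate | COc1cc([C@@H]2c3cc(O[Si](C)(C)C(C)(C)C)c(OC)cc3C=C(CO[Si](C)(C)C(C)(C)C)[C@H]2COC(C)=O)ccc1O
F2 | step 10 | racemic (E)-4-{4-(tert-butyldimethylsilyloxy)-2-[hydroxy(3-methoxy-4-(trimethylsilyloxy)phenyl)methyl]-5-methoxyphenyl}-3-[(tert-butyldimethylsilyloxy)methyl]but-2-en-1-ol | COc1cc(C(O)c2cc(O[Si](C)(C)C(C)(C)C)c(OC)cc2C/C(CO[Si](C)(C)C(C)(C)C)=C\CO)ccc1O[Si](C)(C)C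
F3 | step 10 | racemic (E)-4-{4-(tert-butyldimethylsilyloxy)-2-[hydroxy(4-hydroxy-3-methoxyphenyl)methyl]-5-methoxyphenyl}-3-[(tert-butyldimethylsilyloxy)methyl]but-2-en-1-ol | COc1cc(C(O)c2cc(O[Si](C)(C)C(C)(C)C)c(OC)cc2C/C(CO[Si](C)(C)C(C)(C)C)=C\CO)ccc1O
F4 | step 6 | (Z)-4-(tert-butyldimethylsilyloxy)-3-(tributylstannyl)but-2-en-1-ol | OC/C=C(\[Sn](CCCC)(CCCC)CCCC)CO[Si](C)(C)C(C)(C)C
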